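Z is the complex, L the incoming ligand, D the complex with one exchanged and J the one with two. If I repeat this flask and read D at the end, I expect a curve that has already turned, as in the earlier runs, so I need to know how fast D fades.

| flask | Z | L | remark | time |
|---|---|---|---|---|
| spring | 0.50 M | 0.25 equiv | run made earlier |  |
| winter | 0.50 M | 1 equiv | run made earlier |  |
| summer | 1 M | 0.50 equiv | run made earlier |  |
| flask | 0.50 M | 0.500 equiv |  | 5.0 min |

| run | time / min | D / % | J / % |
|---|---|---|---|
| spring | 0.250 | 11 | 0 |
| spring | 0.833 | 13 | 0 |
| spring | 1.33 | 10 | 0 |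
| spring | 2.00 | 8 | 0 |
| spring | 3.00 | 6 | 2 |
| spring | 4.00 | 0 | 1 |
| winter | 0.333 | 22 | 4 |
| winter | 0.500 | 24 | 5 |
| winter | 0.833 | 24 | 7 |
| winter | 1.33 | 20 | 1 |
| winter | 2.50 | 15 | 3 |
| winter | 4.00 | 14 | 6 |
| summer | 0.833 | 12 | 0 |
| summer | 1.50 | 11 | 5 |
| summer | 2.50 | 7 | 0 |
| summer | 3.00 | 9 | 1 |
| summer | 4.00 | 5 | 0 |

(scatter of a reading: 2 percentage points)



- equivalents of L to Z, everything else as given, that leave most D at 5.0 min
- the amount of D then, in percent of the Z charged
- the amount of D with the amounts as given

I call f the fade constant: ln(earlier D / later D) divided by the time between two readings. It replaces a curve by its mean, as if the fall were pseudo-first-order.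

My first way stays at this Z. Spring holds half the equivalents of this flask and winter twice, so I take the geometric mean of their D at 0.833 min and the mean of their f.

level = 17.7 %
spring f = 0.357 /min, winter f = 0.170 /min, mean fe = 0.263 /min
D at 5.0 min = 5.92 %

My second way starts from summer, with the same equivalents at twice the Z. Summer's f is 0.276 /min, above winter's at the same L molarity, so I try scaling it in proportion to Z, holding the equivalents.

fl = 0.138 /min
D at 5.0 min = 6.75 %

These ends lie close, but their levels and constants part, so the closeness proves nothing. At 0.833 min winter and summer read 0.120 M and 0.120 M of D, so I do not carry summer's percentage across Z, and I take the second level to be the one that cheats. The first constant may cheat late: summer reads a fall at 0.323 /min, then at 0.224 /min, though these readings carry a scatter of 2 percentage points. So I keep the first level and use fe early, then fl, the late fade constant: summer's f scaled to this Z.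

D at 2.00 min = 13.0 %
D at 5.0 min = 8.58 %

The forecast gives 7 % here and 18 % at 2 equiv, holding that “extra L sustains D”.

The flask gives 8.38 % as charged, and 14.1 % at 2.42 equiv.

    D + L ⇌ G + J (K = 0.340, k = 0.680 /M/s)
    Z + D → X (k = 0.0220 /M/s)
    J + L ⇌ G + Q (K = 9.00, k = 0.290 /M/s)
    Z + L ⇌ G + D (K = 0.880, k = 0.130 /M/s)

In this flask D falls from 11.7 % at 2.50 min to 8.38 % at 5.00 min, an f of 0.132 /min beside my fl of 0.138 /min. The neighbour is the same flask read at 2.0 min, where my reckoning put D at 13.0 %. Carried to 5.0 min by fl, that neighbour's D becomes 8.53 %. The neighbour itself holds 12.9 % of D.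

The data are simulated for an exercise, noise included.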